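The runs were computed for an exercise; noise was put on by code.

At early times the readings balance: the teal run at 0.667 min holds 87% substrate and 13% target.

| flask | substrate | coupling partner | initiator | remark | time |
|---|---|---|---|---|---|
| teal | 0.027 M | 0.0297 M | 0.38 mM | run made earlier |  |
| amber | 0.027 M | 0.0297 M | 0.59 mM | run made earlier |  |
| flask | 0.027 M | 0.0297 M | 0.27 mM |  | 4.0 min |

| run | time / min | substrate / % | target / % |
|---|---|---|---|
| teal | 0.667 | 87 | 13 |
| teal | 1.33 | 76 | 27 |
| teal | 2.00 | 64 | 37 |
| teal | 2.50 | 57 | 40 |
| teal | 3.00 | 51 | 49 |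
| teal | 4.00 | 42 | 58 |
| amber | 0.250 | 94 | 8 |
| amber | 0.833 | 79 | 24 |
| amber | 1.33 | 67 | 31 |
| amber | 2.00 | 58 | 44 |
| amber | 3.00 | 45 | 57 |
| amber | 4.00 | 33 | 68 |

(readings scatter by 1.5 percentage points)

* substrate present at 4.0 min, in percent of the substrate charged
* target present at 4.0 min, in percent of the substrate charged

- the earlier runs were read with a standard deviation of 1.5 percentage points

*What does substrate follow?* First order, as read. Let k be the first-order constant. The last readings give 0.217 min⁻¹ for teal and 0.277 min⁻¹ for amber.

*Does k follow the initiator?* Not linearly. Initiator rose 1.55-fold, k 1.28-fold, and the root of the initiator ratio is 1.25.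

*Why a root?* Suppose carriers are made in proportion to initiator, are lost in pairs, and making balances loss (quasi-steady state). Their level then goes as the root of initiator.

*So what do you carry?* Teal gives 1.83 min⁻¹, amber 1.87 min⁻¹, with mean 1.85 min⁻¹. This is the chain constant κ, k divided by the root of the ratio of initiator charged to substrate charged.

*The flask has less initiator than either run. Isn't that a stretch?* Yes, two runs make a thin base. Still, I reckon k = 0.185 min⁻¹, so 47.7% substrate and 52.3% target.

The forecast gives 48% substrate and 52% target: “That is the square-root dependence expected of a radical chain.” It rests on the same root, so our match is no check.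

The flask gives 49.3% substrate and 50.7% target.

    initiator → 2 initiating radical (k = 1.40 × 10⁻⁴ s⁻¹)
    substrate + initiating radical → capped initiator + first chain carrier (k = 8.90 × 10⁶ L mol⁻¹ s⁻¹)
    coupling partner + first chain carrier → target + second chain carrier (k = 5.70 × 10⁵ L mol⁻¹ s⁻¹)
    substrate + second chain carrier → by-product + first chain carrier (k = 2.90 × 10⁵ L mol⁻¹ s⁻¹)
    first chain carrier → ended carrier (k = 5.00 s⁻¹)
    2 second chain carrier → ended chains A (k = 2.10 × 10⁸ L mol⁻¹ s⁻¹)
    2 first chain carrier → ended chains B (k = 7.00 × 10⁶ L mol⁻¹ s⁻¹)
    coupling partner → decomposed reagent (k = 0.00190 s⁻¹)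

In this flask, the step of substrate with second chain carrier had 61% of its turnover up to 4.0 min behind it at 2.00 min, while 98.3% of the initiator stood. By 4.00 min, coupling partner was down to 28% of its charge, with 0.00782 M of decomposed reagent formed, and the flask's own κ reads 1.77 min⁻¹. On a second flask, like this one but with 0.0680 mM initiator, κ gives 69.0% substrate at 4.0 min. At that time the second flask holds 75.6% substrate and 24.4% target.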